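**Retrosynthetic overview**
1. Last bond: the bridging CH2–C7 bond, made by intermolecular Michael addition of decarboxycitrinin (C7 of its vinylogous acid) to the ortho-quinone methide released from the C7 Mannich base of the dihydroxy lactone half.
2. Both halves come from one lactone, (3R,4S)-6,8-dihydroxy-3,4,5-trimethylisochroman-1-one: aminomethylation gives the acceptor half; silylation, partial reduction and desilylation with loss of water give the quinone methide half.
3. Lactone ring: bromination next to the side chain of a (2R,3S)-3-arylbutan-2-ol, Br/Li exchange, CO2, lactonisation.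
4. Stereocentres: trans-epoxide from (2S,3S)-butane-2,3-diol, anti opening by the aryl Grignard reagent (sets C4), Mitsunobu inversion (sets C3).
5. Ring order: benzene ring bought; lactone ring closed; in one half it is recast as the pyran ring of the quinone methide; the two bicycles are joined last.

Assumption: the hydroxy-enone of decarboxycitrinin and of the target is drawn as the 6-hydroxy-8-oxo tautomer of the given SMILES; it equilibrates freely with the 8-hydroxy-6-oxo form, so no step is needed to set it.

**Route**

Step 1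
Reactants: 1 1-bromo-3,5-dimethoxybenzene
Product: 3 2-bromo-4,6-dimethoxybenzaldehyde, via iminium chloride 2 (not isolated)
Conditions: POCl3 (1.5 equiv), DMF, 0 → 90 °C; then ice-water
Reagents that add atoms: N,N-dimethylformamide CN(C)C=O; water O
Why: Vilsmeier–Haack formylation attacks the position para to one methoxy group and ortho to the other (next to bromine) in preference to the more crowded position between the two methoxy groups, and the iminium salt is hydrolysed on work-up; no stereocentre.

Step 2
Reactants: 3 2-bromo-4,6-dimethoxybenzaldehyde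
Product: 4 1-bromo-3,5-dimethoxy-2-methylbenzene
Conditions: Et3SiH (3 equiv), CF3CO2H, CH2Cl2, 0 °C → rt
Reagents that add atoms: none
Why: Ionic hydrogenation: the protonated aldehyde and then the doubly methoxy-stabilised benzylic cation each take hydride from Et3SiH, which leaves the aryl bromide and the ethers untouched.

Step 3
Reactants: 5 (2S,3S)-butane-2,3-diol
Product: 6 (2S,3R)-3-bromobutan-2-yl acetate
Conditions: HBr (33% in AcOH), 0 °C → rt
Reagents that add atoms: hydrogen bromide Br; acetic acid CC(=O)O
Why: Acetoxy-bromination of a 1,2-diol: the monoacetate closes to a cyclic acetoxonium ion that bromide opens by SN2 with inversion at one carbon (both carbons are equivalent in the C2-symmetric diol), which gives the erythro (2S,3R) bromo acetate.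

Step 4
Reactants: 6 (2S,3R)-3-bromobutan-2-yl acetate
Product: 8 (2S,3S)-2,3-dimethyloxirane, via bromohydrin 7 (not isolated)
Conditions: KOH, H2O/ethylene glycol, 40 → 100 °C, product distilled out (bp 54 °C)
Reagents that add atoms: none
Why: Saponification frees the alkoxide, which displaces bromide in an intramolecular Williamson SN2 closure with a second inversion at the same carbon, so the trans (2S,3S) epoxide results.

Step 5
Reactants: 4 1-bromo-3,5-dimethoxy-2-methylbenzene; 8 (2S,3S)-2,3-dimethyloxirane
Product: 10 (2S,3S)-3-(3,5-dimethoxy-2-methylphenyl)butan-2-ol, via aryl Grignard reagent 9 (not isolated)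
Conditions: 4 (1.3 equiv), Mg, THF, reflux; then CuI (10 mol %), 8, −30 → 0 °C; 1 M HCl
Reagents that add atoms: none
Why: Copper-catalysed Grignard opening of an epoxide is an SN2 reaction: attack on either (equivalent) carbon of the C2-symmetric epoxide goes anti, which sets the benzylic centre as S and leaves the carbinol centre S.

Step 6
Reactants: 10 (2S,3S)-3-(3,5-dimethoxy-2-methylphenyl)butan-2-ol
Product: 11 (2R,3S)-3-(3,5-dimethoxy-2-methylphenyl)butan-2-yl 4-nitrobenzoate
Conditions: 4-O2NC6H4CO2H, PPh3, DIAD, toluene, 0 °C → rt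
Reagents that add atoms: 4-nitrobenzoic acid O=C(O)c1ccc(cc1)[N+](=O)[O-]
Why: Mitsunobu reaction: the alcohol is activated as its alkoxyphosphonium salt and displaced by 4-nitrobenzoate with SN2 inversion (2S to 2R), the acidic nitrobenzoic acid being the standard choice for hindered secondary alcohols; the aryl ipso carbon is meta to both methoxy groups, so aryl participation is not favoured.

Step 7
Reactants: 11 (2R,3S)-3-(3,5-dimethoxy-2-methylphenyl)butan-2-yl 4-nitrobenzoate
Product: 12 (2R,3S)-3-(3,5-dimethoxy-2-methylphenyl)butan-2-ol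
Conditions: K2CO3 (0.2 equiv), MeOH, rt
Reagents that add atoms: none
Why: Base-catalysed transesterification cleaves the activated ester at the acyl carbon, so the C–O bond of the new 2R centre is not touched.

Step 8
Reactants: 12 (2R,3S)-3-(3,5-dimethoxy-2-methylphenyl)butan-2-ol
Product: 13 (2R,3S)-3-(2-bromo-3,5-dimethoxy-6-methylphenyl)butan-2-ol
Conditions: NBS (1.05 equiv), MeCN, 0 °C
Reagents that add atoms: N-bromosuccinimide O=C1CCC(=O)N1Br
Why: Electrophilic aromatic bromination goes to the ring position para to one methoxy group and ortho to the other (next to the side chain), the usual site in 5-alkylresorcinol dimethyl ethers, and not to the position flanked by two methoxy groups; the stereocentres are remote.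

Step 9
Reactants: 13 (2R,3S)-3-(2-bromo-3,5-dimethoxy-6-methylphenyl)butan-2-ol
Product: 16 (3R,4S)-6,8-dimethoxy-3,4,5-trimethylisochroman-1-one, via aryllithium alkoxide 14 (not isolated), via hydroxy acid 15 (not isolated)
Conditions: n-BuLi (2.2 equiv), THF, −78 °C; CO2 (g), −78 °C → rt; then 2 M HCl/THF, 40 °C
Reagents that add atoms: carbon dioxide O=C=O
Why: The first equivalent of n-BuLi makes the alkoxide, the second effects fast Br/Li exchange, the aryllithium is carboxylated by CO2 and acid closes the six-membered lactone by acyl substitution with retention at C3, so the 3R,4S (trans-dimethyl) lactone results.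

Step 10
Reactants: 16 (3R,4S)-6,8-dimethoxy-3,4,5-trimethylisochroman-1-one
Product: 17 (3R,4S)-6,8-dihydroxy-3,4,5-trimethylisochroman-1-one
Conditions: BBr3 (4 equiv), CH2Cl2, −78 °C → rt; then H2O
Reagents that add atoms: none
Why: BBr3 cleavage of aryl methyl ethers (bromide attacks the methyl group of the boron-bound ether) frees both phenols, the one peri to the carbonyl first; the lactone and the non-acidic C3 and C4 centres survive at or below room temperature.

Step 11
Reactants: 17 (3R,4S)-6,8-dihydroxy-3,4,5-trimethylisochroman-1-one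
Product: 18 (3R,4S)-6,8-bis(tert-butyldimethylsilyloxy)-3,4,5-trimethylisochroman-1-one
Conditions: TBSCl (2.5 equiv), imidazole (5 equiv), DMF, 40 °C
Reagents that add atoms: tert-butyldimethylsilyl chloride CC(C)(C)[Si](C)(C)Cl
Why: Silylation of both phenols removes the acidic protons that would consume hydride in the reduction step and leaves the lactone untouched.

Step 12
Reactants: 18 (3R,4S)-6,8-bis(tert-butyldimethylsilyloxy)-3,4,5-trimethylisochroman-1-one
Product: 19 (3R,4S)-6,8-bis(tert-butyldimethylsilyloxy)-3,4,5-trimethylisochroman-1-ol (both C1 epimers)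
Conditions: i-Bu2AlH (1.2 equiv), CH2Cl2, −78 °C; then aq. KNaC4H4O6 (potassium sodium tartrate)
Reagents that add atoms: none
Why: i-Bu2AlH adds once to the lactone at −78 °C and the tetrahedral aluminium alkoxide is stable until work-up, so reduction stops at the lactol; the aryl silyl ethers are inert.

Step 13
Reactants: 19 (3R,4S)-6,8-bis(tert-butyldimethylsilyloxy)-3,4,5-trimethylisochroman-1-ol
Product: 21 decarboxycitrinin [(3R,4S)-6-hydroxy-3,4,5-trimethyl-3,4-dihydro-8H-isochromen-8-one], via lactol triol 20 (not isolated)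
Conditions: aq. HF (48%), MeCN, 0 °C → rt; pH 5 phosphate buffer work-up, concentrate from toluene
Reagents that add atoms: none
Why: Desilylation by HF frees the phenols, and the 6-hydroxyl para to C1 then expels the lactol hydroxyl in an acid-assisted 1,6-elimination of water to the conjugated quinone methide; C3 and C4 are not involved.

Step 14
Reactants: 17 (3R,4S)-6,8-dihydroxy-3,4,5-trimethylisochroman-1-one
Product: 22 (3R,4S)-7-[(dimethylamino)methyl]-6,8-dihydroxy-3,4,5-trimethylisochroman-1-one
Conditions: CH2=NMe2+ I− (1.1 equiv), Et3N (1.1 equiv), CH2Cl2, 0 °C → rt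
Reagents that add atoms: dimethylmethylideneammonium iodide C=[N+](C)C.[I-]
Why: Mannich reaction (electrophilic aminomethylation of a phenol by the preformed iminium salt) at C7, the only unsubstituted ring position and flanked by both hydroxyl groups; no stereocentre is formed.

Step 15
Reactants: 21 decarboxycitrinin; 22 (3R,4S)-7-[(dimethylamino)methyl]-6,8-dihydroxy-3,4,5-trimethylisochroman-1-one
Product: 24 dicitrinone G, via ortho-quinone methide 23 (not isolated)
Conditions: 21 (1.0 equiv), 22 (1.1 equiv), 1,4-dioxane, 100 °C, Ar sweep, 3 h; then dilute aq. NaH2PO4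
Reagents that add atoms: none
Why: On heating, the zwitterionic Mannich base loses Me2NH to the ortho-quinone methide, an enone whose exocyclic CH2 is the only acceptor site, and C7 of 21, the alpha-carbon of a cyclic vinylogous acid, adds to it in an intermolecular Michael reaction driven by re-aromatisation of the lactone ring; no stereocentre is formed and the four existing ones are untouched.

**Compound list**

1 | 1-bromo-3,5-dimethoxybenzene | COc1cc(Br)cc(OC)c1 | starting material
2 | N-[(2-bromo-4,6-dimethoxyphenyl)methylidene]-N-methylmethanaminium chloride | COc1cc(Br)c(C=[N+](C)C)c(OC)c1.[Cl-] | intermediate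
3 | 2-bromo-4,6-dimethoxybenzaldehyde | COc1cc(Br)c(C=O)c(OC)c1 | intermediate
4 | 1-bromo-3,5-dimethoxy-2-methylbenzene | COc1cc(Br)c(C)c(OC)c1 | intermediate
5 | (2S,3S)-butane-2,3-diol | C[C@H](O)[C@H](C)O | starting material
6 | (2S,3R)-3-bromobutan-2-yl acetate | C[C@H](OC(C)=O)[C@@H](C)Br | intermediate
7 | (2S,3R)-3-bromobutan-2-ol | C[C@H](O)[C@@H](C)Br | intermediate
8 | (2S,3S)-2,3-dimethyloxirane (trans-2,3-epoxybutane) | C[C@H]1[C@H](C)O1 | intermediate
9 | (3,5-dimethoxy-2-methylphenyl)magnesium bromide | COc1cc([Mg]Br)c(C)c(OC)c1 | intermediate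
10 | (2S,3S)-3-(3,5-dimethoxy-2-methylphenyl)butan-2-ol | C[C@H](O)[C@@H](C)c1cc(OC)cc(OC)c1C | intermediate
11 | (2R,3S)-3-(3,5-dimethoxy-2-methylphenyl)butan-2-yl 4-nitrobenzoate | C[C@@H](OC(=O)c1ccc(cc1)[N+](=O)[O-])[C@@H](C)c1cc(OC)cc(OC)c1C | intermediate
12 | (2R,3S)-3-(3,5-dimethoxy-2-methylphenyl)butan-2-ol | C[C@@H](O)[C@@H](C)c1cc(OC)cc(OC)c1C | intermediate
13 | (2R,3S)-3-(2-bromo-3,5-dimethoxy-6-methylphenyl)butan-2-ol | C[C@@H](O)[C@@H](C)c1c(Br)c(OC)cc(OC)c1C | intermediate
14 | lithium (2R,3S)-3-(2-lithio-3,5-dimethoxy-6-methylphenyl)butan-2-olate | C[C@@H](O[Li])[C@@H](C)c1c([Li])c(OC)cc(OC)c1C | intermediate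
15 | 2-[(2S,3R)-3-hydroxybutan-2-yl]-4,6-dimethoxy-3-methylbenzoic acid | C[C@@H](O)[C@@H](C)c1c(C(=O)O)c(OC)cc(OC)c1C | intermediate
16 | (3R,4S)-6,8-dimethoxy-3,4,5-trimethylisochroman-1-one | COc1cc(OC)c2C(=O)O[C@H](C)[C@@H](C)c2c1C | intermediate
17 | (3R,4S)-6,8-dihydroxy-3,4,5-trimethylisochroman-1-one | Oc1cc(O)c2C(=O)O[C@H](C)[C@@H](C)c2c1C | intermediate
18 | (3R,4S)-6,8-bis(tert-butyldimethylsilyloxy)-3,4,5-trimethylisochroman-1-one | CC(C)(C)[Si](C)(C)Oc1cc(O[Si](C)(C)C(C)(C)C)c2C(=O)O[C@H](C)[C@@H](C)c2c1C | intermediate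
19 | (3R,4S)-6,8-bis(tert-butyldimethylsilyloxy)-3,4,5-trimethylisochroman-1-ol (both C1 epimers) | CC(C)(C)[Si](C)(C)Oc1cc(O[Si](C)(C)C(C)(C)C)c2C(O)O[C@H](C)[C@@H](C)c2c1C | intermediate
20 | (3R,4S)-3,4,5-trimethylisochromane-1,6,8-triol | Oc1cc(O)c2C(O)O[C@H](C)[C@@H](C)c2c1C | intermediate
21 | decarboxycitrinin, (3R,4S)-6-hydroxy-3,4,5-trimethyl-3,4-dihydro-8H-isochromen-8-one | CC1=C2C(=CO[C@H](C)[C@H]2C)C(=O)C=C1O | intermediate
22 | (3R,4S)-7-[(dimethylamino)methyl]-6,8-dihydroxy-3,4,5-trimethylisochroman-1-one | CN(C)Cc1c(O)c(C)c2c(c1O)C(=O)O[C@H](C)[C@H]2C | intermediate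
23 | (3R,4S)-8-hydroxy-3,4,5-trimethyl-7-methylidene-3,4-dihydro-1H-isochromene-1,6(7H)-dione | C=C1C(=O)C(C)=C2C(=C1O)C(=O)O[C@H](C)[C@H]2C | intermediate
24 | dicitrinone G, (3R,4S)-6,8-dihydroxy-7-{[(3R,4S)-6-hydroxy-3,4,5-trimethyl-8-oxo-3,4-dihydro-8H-isochromen-7-yl]methyl}-3,4,5-trimethylisochroman-1-one | CC1=C2C(=CO[C@H](C)[C@H]2C)C(=O)C(Cc2c(O)c(C)c3c(c2O)C(=O)O[C@H](C)[C@H]3C)=C1O | target

**Count**

Total steps: 15. Longest linear sequence: 12 steps (1, 2, 5 to 13, 15); steps 3 and 4 feed step 5, and step 14 feeds step 15.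

**Steps most likely to fail, with fallbacks**

Step 6 (Mitsunobu inversion next to a branched benzylic carbon; elimination to the styrene or partial retention could erode it). The fallback replaces SN2 inversion by oxidation and substrate-controlled reduction. It sets out from 10: Dess–Martin periodinane (buffered with NaHCO3, CH2Cl2, 0 °C) gives (3S)-3-(3,5-dimethoxy-2-methylphenyl)butan-2-one F1 without touching the benzylic centre. LiBH(s-Bu)3 in THF at −78 °C then delivers hydride anti to the aryl group (Felkin–Anh control), which gives the syn alcohol 12 directly. Any minor (2S,3S) isomer is 10 and is recycled. The route is rejoined at 12, and step 7 is no longer needed.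

Step 8 (site of bromination: C6 against the position between the methoxy groups). The fallback installs the C1 carbon through the side-chain oxygen, so only C6 can be reached. It sets out from 12: MOMCl and i-Pr2NEt give 1-[(2S,3R)-3-(methoxymethoxy)butan-2-yl]-3,5-dimethoxy-2-methylbenzene F2. Catalytic TMSOTf (CH2Cl2, −40 °C) closes it in an oxa-Pictet–Spengler reaction to (3R,4S)-6,8-dimethoxy-3,4,5-trimethylisochromane F3. DDQ in wet CH2Cl2 oxidises the doubly activated benzylic ether position to (3R,4S)-6,8-dimethoxy-3,4,5-trimethylisochroman-1-ol F4, and Dess–Martin periodinane takes the lactol to the lactone. The route is rejoined at 16.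

Step 15 (the union: 21 is heat- and nucleophile-sensitive and could add through oxygen or self-condense; step 13, which makes it, carries the same sensitivity). The fallback keeps the Michael union but uses a plain resorcinol as donor and builds the quinone methide ring last. It sets out from 12 and 22: BBr3 (CH2Cl2, −78 °C → rt) converts 12 into 5-[(2S,3R)-3-hydroxybutan-2-yl]-4-methylbenzene-1,3-diol F5. Heated with 22 in dioxane, F5 adds through the ring carbon between its two hydroxyls (the other free position is shielded by the branched side chain) to quinone methide 23. This gives (3R,4S)-7-({2,6-dihydroxy-4-[(2S,3R)-3-hydroxybutan-2-yl]-3-methylphenyl}methyl)-6,8-dihydroxy-3,4,5-trimethylisochroman-1-one F6. Its single remaining aromatic C–H is then formylated with HC(OEt)3 and CF3CO2H; the side-chain hydroxyl closes onto the formyl carbon and loss of ethanol gives the quinone methide. The route is rejoined at 24, and steps 11 to 13 are not needed.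

**Further compounds**

F1 | step 6 | (3S)-3-(3,5-dimethoxy-2-methylphenyl)butan-2-one | CC(=O)[C@@H](C)c1cc(OC)cc(OC)c1C
F2 | step 8 | 1-[(2S,3R)-3-(methoxymethoxy)butan-2-yl]-3,5-dimethoxy-2-methylbenzene | C[C@@H](OCOC)[C@@H](C)c1cc(OC)cc(OC)c1C
F3 | step 8 | (3R,4S)-6,8-dimethoxy-3,4,5-trimethylisochromane | COc1cc(OC)c2CO[C@H](C)[C@@H](C)c2c1C
F4 | step 8 | (3R,4S)-6,8-dimethoxy-3,4,5-trimethylisochroman-1-ol | COc1cc(OC)c2C(O)O[C@H](C)[C@@H](C)c2c1C
F5 | step 15 | 5-[(2S,3R)-3-hydroxybutan-2-yl]-4-methylbenzene-1,3-diol | C[C@@H](O)[C@@H](C)c1cc(O)cc(O)c1C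
F6 | step 15 | (3R,4S)-7-({2,6-dihydroxy-4-[(2S,3R)-3-hydroxybutan-2-yl]-3-methylphenyl}methyl)-6,8-dihydroxy-3,4,5-trimethylisochroman-1-one | C[C@@H](O)[C@@H](C)c1cc(O)c(Cc2c(O)c(C)c3c(c2O)C(=O)O[C@H](C)[C@H]3C)c(O)c1C
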